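Monday's run, at 31 mM of substrate, stood at 91.1% target after 4.00 min, and the meeting opened by asking what the new row of flasks holds at 6.0 min.

| flask | substrate | solid reagent | remark | time |
|---|---|---|---|---|
| Friday's | 0.35 mM | 2 equiv | run made earlier |  |
| Tuesday's | 3.6 mM | 2 equiv | run made earlier |  |
| Monday's | 31 mM | 2 equiv | run made earlier |  |
| violet | 0.40 mM | 2.00 equiv |  | 6.0 min |
| amber | 1.2 mM | 2.00 equiv |  | 6.0 min |
| green | 3.0 mM | 2.00 equiv |  | 6.0 min |
| teal | 10 mM | 2.00 equiv |  | 6.0 min |
| blue | 30 mM | 2.00 equiv |  | 6.0 min |

- Friday's (time / min: target / %): 0.333: 23.2; 0.667: 48.0; 1.33: 71.4; 2.00: 79.6; 4.00: 91.3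
- Tuesday's (time / min: target / %): 0.333: 23.1; 0.667: 47.7; 1.33: 71.4; 2.00: 79.6; 4.00: 90.9
- Monday's (time / min: target / %): 0.417: 30.1; 1.00: 62.7; 2.00: 79.9; 3.00: 86.2; 4.00: 91.1

(standard deviation of a reading: 0.5 percentage points)

- given per volume of solution although it is solid: solid reagent
- the earlier runs were read with a standard deviation of 0.5 percentage points
- at the start none of the solid reagent is in solution
- "hardly changes" means that all values lie within two and a half points (for a concentration: within two and a half percent of the largest)

- amount of target at the end, in percent of the substrate charged for violet, amber, green, teal, blue, in this order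
- how the row runs (falls, then rises / falls all the way / rises, then falls / hardly changes / rises all the way)

The first speaker solved the two ends. Friday's run, at 0.35 mM, read 91.3% at the same time, a gap of 0.2 percentage points against a reading scatter of 0.5 points. She argued that the new flasks lie between those ends, so one curve should join them.

The second speaker asked how far that curve still climbs past the last reading. The minute-taker answered with his own reckoning. Averaged over Friday's and Monday's runs, the share of the charge not yet target was 20.2% at 2.00 min and 8.80% at 4.00 min. That gives 1.66 min as the time in which this share falls to half, the tail half-time. Carried on to 6.0 min, it leaves 3.82%, so target stands at 96.2%.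

The third speaker tabled the forecast: 96%, 96%, 96%, 96% and 96%, a row that hardly changes, on the ground that the earlier runs “trace essentially the same percent-against-time curve, within reading error”. The minute-taker's figure stands 0.18 points from it.

Violet, amber, green, teal and blue gave 95.3%, 95.3%, 95.3%, 95.3% and 95.3%, and the row hardly changes.

    substrate → intermediate A (k = 0.0320 s⁻¹)
    substrate → intermediate B (k = 0.00860 s⁻¹)
    intermediate A ⇌ intermediate C (K = 0.380, k = 0.00740 s⁻¹)
    intermediate A → target (k = 0.0830 s⁻¹)
    intermediate B ⇌ intermediate D (K = 0.130, k = 0.00680 s⁻¹)
    intermediate A ⇌ intermediate B (K = 0.910, k = 0.00630 s⁻¹)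
    2 partner → homo dimer (k = 0.660 M⁻¹ s⁻¹)
    solid reagent ⇌ partner, rate k8*(cs8 - [partner]) while solid is left; crystals form when [partner] > cs8 (solubility = 0.340 mM, k = 0.0800 s⁻¹)

In violet the step from substrate to intermediate A had half of its turnover behind it by 0.285 min and the step from intermediate A to target by 0.661 min, and at 3.00 min substrate stood at 0.0670%, target at 86.8% and intermediate B at 9.83%. From then to 6.00 min intermediate B fell to 3.63% while the share not yet target fell to half on average every 2.02 min, longer than the tail half-time of 1.66 min, and blue, holding 99.4% of its solid reagent against violet's 51.3%, had over the same minutes an average of 2.02 min, also longer than 1.66 min, and stood at 100% target at 60.0 min.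

(The readings were generated by integration from invented constants.)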